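## Retrosynthetic overview

1. Last bond: the exocyclic C5=CH, by vinylogous aldol condensation of a 3-aryltetronic acid with the (R)-chromanol aldehyde; the Z geometry is set thermodynamically.
2. Key bond: tetronic acid C3 to the aryl ring. The electron-rich hydroquinone carbon is used in its oxidised, electrophilic form (2-prenyl-1,4-benzoquinone), so two natively nucleophilic carbons are joined by conjugate addition and re-aromatisation, without protecting groups.
3. Quinone: from 1,4-dimethoxybenzene by ortho-lithiation/prenylation and oxidative demethylation.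
4. Aldehyde: from commercial 6-cyano-2,2-dimethylchromene by asymmetric epoxidation (sets the R carbinol), benzylic hydrogenolysis and nitrile-to-aldehyde reduction.
5. Rings: the furanone and benzopyran rings are bought intact. The only ring events are the transient oxirane (formed, then opened) and the regeneration of the aromatic hydroquinone ring in the key step, before the final condensation.

Assumption: 1,4-dimethoxybenzene, prenyl bromide, tetronic acid and 2,2-dimethyl-2H-chromene-6-carbonitrile are taken as commercial; the target is the (Z)-alkylidene, (R)-carbinol isomer read from the SMILES.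

## Route

Step 1
Reactants: 1 1,4-dimethoxybenzene; 2 1-bromo-3-methylbut-2-ene (prenyl bromide)
Product: 4 1,4-dimethoxy-2-(3-methylbut-2-en-1-yl)benzene, via aryllithium 3 (not isolated)
Conditions: n-BuLi (1.1 equiv), TMEDA (1.1 equiv), THF, 0 °C to rt, 2 h; then 2 (1.2 equiv), –78 °C to rt
Reagents that add atoms: none
Why: Directed ortho-lithiation (the methoxy group guides n-BuLi/TMEDA to the adjacent C–H) followed by SN2 alkylation of the aryllithium at the primary carbon of the allylic bromide gives the linear prenyl arene, and no stereocenter is formed.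

Step 2
Reactants: 4 1,4-dimethoxy-2-(3-methylbut-2-en-1-yl)benzene
Product: 5 2-(3-methylbut-2-en-1-yl)cyclohexa-2,5-diene-1,4-dione (2-prenyl-1,4-benzoquinone)
Conditions: (NH4)2Ce(NO3)6 (2.5 equiv), MeCN/H2O 2:1, 0 °C, 20 min; used at once
Reagents that add atoms: water, O
Why: Oxidative demethylation, in which two one-electron oxidations by tetravalent cerium convert the electron-rich hydroquinone dimethyl ether (oxidised far more easily than the trisubstituted alkene) into the quinone through addition of water and loss of two molecules of methanol.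

Step 3
Reactants: 5 2-prenyl-1,4-benzoquinone; 6 tetronic acid (4-hydroxyfuran-2(5H)-one)
Product: 8 3-[2,5-dihydroxy-4-(3-methylbut-2-en-1-yl)phenyl]-4-hydroxyfuran-2(5H)-one, via ene-dione Michael adduct 7 (not isolated)
Conditions: 6 (1.5 equiv), aq. NaOAc/AcOH buffer (pH 5)/MeCN 1:1, degassed, Ar, slow addition of 5, rt, 4 h; then 1 M HCl to pH 2; SiO2 to remove the minor 2,6-regioisomer
Reagents that add atoms: none
Why: Michael addition of the soft tetronate C3 carbanion (fully ionised at pH 5) to the quinone, which acts as the electrophilic, polarity-reversed form of the normally nucleophilic hydroquinone ring (quinone α-arylation of a 1,3-dicarbonyl); attack goes to C5, the unhindered position para to the prenyl group and β to the C1 carbonyl that the alkyl donor does not deactivate, enolisation of adduct 7 restores the aromatic ring as the free hydroquinone, the amine-free weakly acidic medium avoids base-induced isomerisation of the prenylquinone to a chromenol, and the electron-poor product is not re-oxidised by the electron-richer quinone 5.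

Step 4
Reactants: 9 2,2-dimethyl-2H-chromene-6-carbonitrile
Product: 10 (3R,4R)-3,4-epoxy-2,2-dimethylchromane-6-carbonitrile
Conditions: (R,R)-(salen)MnCl [(R,R)-N,N'-bis(3,5-di-tert-butylsalicylidene)cyclohexane-1,2-diamine manganese chloride, C36H52ClMnN2O2] (2 mol%), 4-phenylpyridine N-oxide (10 mol%), aq. NaOCl (1.5 equiv, Na2HPO4 buffer, pH 11.3), CH2Cl2, 0 °C; recrystallisation to >99% ee
Reagents that add atoms: sodium hypochlorite, [Na+].[O-]Cl
Why: Jacobsen–Katsuki epoxidation, in which the oxo-manganese salen species delivers oxygen to one enantioface of the cis-disubstituted styrene-type alkene, and the (R,R) catalyst gives the (3R,4R) epoxide of this benchmark chromene in about 97% ee, which sets the configuration of the future carbinol carbon.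

Step 5
Reactants: 10 (3R,4R)-3,4-epoxy-2,2-dimethylchromane-6-carbonitrile
Product: 11 (3R)-3-hydroxy-2,2-dimethyl-3,4-dihydro-2H-chromene-6-carbonitrile
Conditions: H2 (1 atm), 10% Pd/C (5 mol% Pd), EtOAc, rt, about 2 h (stopped at full conversion of 10)
Reagents that add atoms: none
Why: Hydrogenolysis of the benzylic C4–O bond of the aryl epoxide on palladium leaves the C3–O bond untouched, so the C3 configuration (R, CIP order unchanged) is carried over from the epoxide, and the aryl nitrile is not reduced at 1 atm in neutral ethyl acetate.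

Step 6
Reactants: 11 (3R)-3-hydroxy-2,2-dimethyl-3,4-dihydro-2H-chromene-6-carbonitrile
Product: 13 (3R)-3-hydroxy-2,2-dimethyl-3,4-dihydro-2H-chromene-6-carbaldehyde, via aluminium aldimine 12 (not isolated)
Conditions: i-Bu2AlH (2.5 equiv), CH2Cl2, –78 to –40 °C; then 1 M HCl, 0 °C to rt
Reagents that add atoms: water, O
Why: Partial reduction of a nitrile with i-Bu2AlH, in which the first equivalent deprotonates the alcohol, one hydride adds to the nitrile to give the N-aluminio aldimine 12 that resists further reduction at low temperature, and acidic work-up hydrolyses it to the aldehyde without touching the carbinol center.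

Step 7
Reactants: 8 3-[2,5-dihydroxy-4-(3-methylbut-2-en-1-yl)phenyl]-4-hydroxyfuran-2(5H)-one; 13 (3R)-3-hydroxy-2,2-dimethyl-3,4-dihydro-2H-chromene-6-carbaldehyde
Product: 15 (5Z)-3-[2,5-dihydroxy-4-(3-methylbut-2-en-1-yl)phenyl]-4-hydroxy-5-{[(3R)-3-hydroxy-2,2-dimethyl-3,4-dihydro-2H-chromen-6-yl]methylidene}furan-2(5H)-one, via aldol adduct 14 (not isolated)
Conditions: DBU (4 equiv), MeCN (degassed), Ar, rt to 50 °C, 12 h; then 1 M HCl
Reagents that add atoms: none
Why: Vinylogous aldol condensation, in which DBU generates the dienolate of the 3-aryltetronate, its C5 adds to the aldehyde, and E1cB loss of water from adduct 14 under equilibrating conditions gives the thermodynamically preferred Z-alkylidene (aryl syn to the ring oxygen and away from the C4 oxygen), as known for the aspulvinone series, while exclusion of air protects the hydroquinone and the chroman carbinol center is not epimerisable.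

## Compound list

1 | 1,4-dimethoxybenzene | COc1ccc(OC)cc1 | starting material
2 | 1-bromo-3-methylbut-2-ene (prenyl bromide) | CC(C)=CCBr | starting material
3 | (2,5-dimethoxyphenyl)lithium | COc1ccc(OC)c([Li])c1 | intermediate (not isolated)
4 | 1,4-dimethoxy-2-(3-methylbut-2-en-1-yl)benzene | COc1ccc(OC)c(CC=C(C)C)c1 | intermediate
5 | 2-(3-methylbut-2-en-1-yl)cyclohexa-2,5-diene-1,4-dione | CC(C)=CCC1=CC(=O)C=CC1=O | intermediate
6 | tetronic acid (4-hydroxyfuran-2(5H)-one) | OC1=CC(=O)OC1 | starting material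
7 | 5-(4-hydroxy-2-oxo-2,5-dihydrofuran-3-yl)-2-(3-methylbut-2-en-1-yl)cyclohex-2-ene-1,4-dione | CC(C)=CCC1=CC(=O)C(CC1=O)C1=C(O)COC1=O | intermediate (not isolated)
8 | 3-[2,5-dihydroxy-4-(3-methylbut-2-en-1-yl)phenyl]-4-hydroxyfuran-2(5H)-one | CC(C)=CCc1cc(O)c(cc1O)C1=C(O)COC1=O | intermediate
9 | 2,2-dimethyl-2H-chromene-6-carbonitrile | CC1(C)C=Cc2cc(C#N)ccc2O1 | starting material
10 | (3R,4R)-3,4-epoxy-2,2-dimethylchromane-6-carbonitrile | N#Cc1ccc2c(c1)[C@H]3O[C@H]3C(C)(C)O2 | intermediate
11 | (3R)-3-hydroxy-2,2-dimethyl-3,4-dihydro-2H-chromene-6-carbonitrile | N#Cc1ccc2c(c1)C[C@@H](O)C(C)(C)O2 | intermediate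
12 | N,O-bis(diisobutylaluminio) aldimine of 13 | CC(C)C[Al](CC(C)C)N=Cc1ccc2c(c1)C[C@@H](O[Al](CC(C)C)CC(C)C)C(C)(C)O2 | intermediate (not isolated)
13 | (3R)-3-hydroxy-2,2-dimethyl-3,4-dihydro-2H-chromene-6-carbaldehyde | O=Cc1ccc2c(c1)C[C@@H](O)C(C)(C)O2 | intermediate
14 | 3-[2,5-dihydroxy-4-(3-methylbut-2-en-1-yl)phenyl]-4-hydroxy-5-{hydroxy[(3R)-3-hydroxy-2,2-dimethyl-3,4-dihydro-2H-chromen-6-yl]methyl}furan-2(5H)-one (diastereomer mixture at the two new carbons) | CC(C)=CCc1cc(O)c(cc1O)C1=C(O)C(OC1=O)C(O)c1ccc2c(c1)C[C@@H](O)C(C)(C)O2 | intermediate (not isolated)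
15 | (5Z)-3-[2,5-dihydroxy-4-(3-methylbut-2-en-1-yl)phenyl]-4-hydroxy-5-{[(3R)-3-hydroxy-2,2-dimethyl-3,4-dihydro-2H-chromen-6-yl]methylidene}furan-2(5H)-one | CC(C)=CCc1cc(O)c(C2=C(O)/C(=C/c3ccc4c(c3)C[C@@H](O)C(C)(C)O4)OC2=O)cc1O | target

## Step count and risks

Total step count: 7. Longest linear sequence: 4 steps (9 → 10 → 11 → 13 → 15, or 1 → 4 → 5 → 8 → 15).

**Step 3 (most at risk).** The quinone addition may give too much of the 2,6-regioisomer, or the prenylquinone may isomerise or over-oxidise the product. The fallback sets out from 1 and comes back to the route at 8, fixing the para pattern by substitution instead of by addition selectivity.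
- 1 is dibrominated (Br2, AcOH, rt) to 1,4-dibromo-2,5-dimethoxybenzene F1.
- Exchange of one bromine (n-BuLi, 1.0 equiv, THF, –78 °C) gives (4-bromo-2,5-dimethoxyphenyl)lithium F2, which is alkylated in the flask with 2 to 1-bromo-2,5-dimethoxy-4-(3-methylbut-2-en-1-yl)benzene F3.
- F3 and 6 are joined by palladium-catalysed α-arylation of the cyclic 1,3-dicarbonyl (Pd(OAc)2, 2-di-tert-butylphosphino-2',4',6'-triisopropylbiphenyl, K3PO4, dioxane, 90 °C) to 3-[2,5-dimethoxy-4-(3-methylbut-2-en-1-yl)phenyl]-4-hydroxyfuran-2(5H)-one F4.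
- (NH4)2Ce(NO3)6 in MeCN/H2O at 0 °C unmasks the ring as 2-(4-hydroxy-2-oxo-2,5-dihydrofuran-3-yl)-5-(3-methylbut-2-en-1-yl)cyclohexa-2,5-diene-1,4-dione F5, and Na2S2O4 (aq., EtOAc, rt) reduces F5 to 8.

**Step 7.** The vinylogous aldol on the unprotected hydroquinone may be sluggish or suffer oxidation under base. The fallback sets out from 6 and 13 and comes back at 15, exchanging the order of the last two bond formations.
- 6 is O-methylated (MeOH, cat. H2SO4, reflux) to 4-methoxyfuran-2(5H)-one F6.
- Its C5 lithium dienolate (LiN(i-Pr)2, 2.2 equiv, THF, –78 °C) adds to 13 to give 5-{hydroxy[(3R)-3-hydroxy-2,2-dimethyl-3,4-dihydro-2H-chromen-6-yl]methyl}-4-methoxyfuran-2(5H)-one F7.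
- F7 is dehydrated (p-TsOH, toluene, 80 °C; no prenyl group is present in this fragment) to (Z)-5-{[(3R)-3-hydroxy-2,2-dimethyl-3,4-dihydro-2H-chromen-6-yl]methylidene}-4-methoxyfuran-2(5H)-one F8.
- SN2 demethylation (LiCl, DMF, 120 °C) gives (Z)-4-hydroxy-5-{[(3R)-3-hydroxy-2,2-dimethyl-3,4-dihydro-2H-chromen-6-yl]methylidene}furan-2(5H)-one F9.
- The free C3 of F9 adds to quinone 5 under the conditions of step 3 and gives, through 5-[(5Z)-4-hydroxy-5-{[(3R)-3-hydroxy-2,2-dimethyl-3,4-dihydro-2H-chromen-6-yl]methylidene}-2-oxo-2,5-dihydrofuran-3-yl]-2-(3-methylbut-2-en-1-yl)cyclohex-2-ene-1,4-dione F10, the target 15.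

**Step 5.** Hydrogenolysis may touch the nitrile, or acid traces on the catalyst may rearrange the epoxide to the achiral chroman-3-one. The fallback sets out from 10 and comes back at 11 with no metal surface.
- The epoxide is opened at the benzylic carbon by bromide (LiBr, AcOH, THF, 0 °C; inversion at C4, C3 untouched) to the trans-bromohydrin (3S,4S)-4-bromo-3-hydroxy-2,2-dimethyl-3,4-dihydro-2H-chromene-6-carbonitrile F11. The C3 descriptor changes only because bromine raises the CIP rank of C4.
- The C–Br bond is removed by radical chain reduction (Bu3SnH, AIBN, toluene, 80 °C) to give 11.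

## Further compounds

F1 | step 3 | 1,4-dibromo-2,5-dimethoxybenzene | COc1cc(Br)c(OC)cc1Br
F2 | step 3 | (4-bromo-2,5-dimethoxyphenyl)lithium | COc1cc(Br)c(OC)cc1[Li]
F3 | step 3 | 1-bromo-2,5-dimethoxy-4-(3-methylbut-2-en-1-yl)benzene | COc1cc(CC=C(C)C)c(OC)cc1Br
F4 | step 3 | 3-[2,5-dimethoxy-4-(3-methylbut-2-en-1-yl)phenyl]-4-hydroxyfuran-2(5H)-one | COc1cc(CC=C(C)C)c(OC)cc1C1=C(O)COC1=O
F5 | step 3 | 2-(4-hydroxy-2-oxo-2,5-dihydrofuran-3-yl)-5-(3-methylbut-2-en-1-yl)cyclohexa-2,5-diene-1,4-dione | CC(C)=CCC1=CC(=O)C(=CC1=O)C1=C(O)COC1=O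
F6 | step 7 | 4-methoxyfuran-2(5H)-one | COC1=CC(=O)OC1
F7 | step 7 | 5-{hydroxy[(3R)-3-hydroxy-2,2-dimethyl-3,4-dihydro-2H-chromen-6-yl]methyl}-4-methoxyfuran-2(5H)-one | COC1=CC(=O)OC1C(O)c1ccc2c(c1)C[C@@H](O)C(C)(C)O2
F8 | step 7 | (Z)-5-{[(3R)-3-hydroxy-2,2-dimethyl-3,4-dihydro-2H-chromen-6-yl]methylidene}-4-methoxyfuran-2(5H)-one | COC1=CC(=O)O/C1=C\c1ccc2c(c1)C[C@@H](O)C(C)(C)O2
F9 | step 7 | (Z)-4-hydroxy-5-{[(3R)-3-hydroxy-2,2-dimethyl-3,4-dihydro-2H-chromen-6-yl]methylidene}furan-2(5H)-one | OC1=CC(=O)O/C1=C\c1ccc2c(c1)C[C@@H](O)C(C)(C)O2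
F10 | step 7 | 5-[(5Z)-4-hydroxy-5-{[(3R)-3-hydroxy-2,2-dimethyl-3,4-dihydro-2H-chromen-6-yl]methylidene}-2-oxo-2,5-dihydrofuran-3-yl]-2-(3-methylbut-2-en-1-yl)cyclohex-2-ene-1,4-dione | CC(C)=CCC1=CC(=O)C(CC1=O)C1=C(O)/C(=C/c2ccc3c(c2)C[C@@H](O)C(C)(C)O3)OC1=O
F11 | step 5 | (3S,4S)-4-bromo-3-hydroxy-2,2-dimethyl-3,4-dihydro-2H-chromene-6-carbonitrile (trans) | N#Cc1ccc2c(c1)[C@H](Br)[C@@H](O)C(C)(C)O2
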